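**Retrosynthetic overview** (ansa numbering: amide carbonyl C1 along the chain to the benzylic carbon C15; arene C16–C21, nitrogen on C20)

1. The hydroxyquinone is unveiled last from a tris-MOM-protected 1,2,4-trioxygenated arene; before that the 19-membered lactam (second ring) is closed by intramolecular copper-catalysed N-arylation of a C1 primary amide by the C20 aryl bromide.
2. C7–C8 is cut to an (E)-alkenylzinc (hydrozirconation of a C8≡C9 methylalkyne) and the (S)-α-methoxy aldehyde C1–C7 (from (S)-5-(hydroxymethyl)oxolan-2-one); chelation control sets C7.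
3. C15–C16 is cut to an arylzinc (directed lithiation of 1,2,4-tris(methoxymethoxy)benzene) and the C15 oxocarbenium ion of the finished oxane; bromine is then placed on C20.
4. The oxane (O, C11–C15; first ring) comes from a furan by oxidative ring expansion. The enabling feature is that ring O–C11 is a carbinol unit flanked by four carbons carrying oxygen at C12, a C13/C14 unsaturation site with the C14 methyl, and acetal-level C15, which is exactly a 2-(α-hydroxyalkyl)-4-methylfuran after oxidation. C12=O then gives the OMe, C13=C14 gives the C14 methyl stereocentre, and the C15 acetal gives the aryl C-glycoside.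
5. The furylcarbinol comes from a syn-aldol of 4-methylfuran-2-carbaldehyde, which sets C10 and C11.

Key step: step 3

Remark: the C15 anomers formed in the ring expansion and acetalisation are carried on unseparated (major trans anomer drawn), because C15 is re-ionised at the arylation; the four starting materials are taken as catalogue chemicals.

**Step 1**
Reactants: 1 4-methylfuran-2-carbaldehyde; 2 (4R)-4-benzyl-3-propanoyl-1,3-oxazolidin-2-one
Product: 4 (4R)-4-benzyl-3-[(2R,3R)-3-hydroxy-2-methyl-3-(4-methylfuran-2-yl)propanoyl]-1,3-oxazolidin-2-one, via Z-boron enolate 3 (not isolated)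
Conditions: 2, Bu2BOTf, i-Pr2NEt, CH2Cl2, 0 °C; then 1, −78 → 0 °C; pH 7 buffer/MeOH work-up
Reagents that add atoms: none
Why: Evans syn-aldol reaction, in which the Z-boron enolate should react through a closed Zimmerman–Traxler chair on the face away from the benzyl group and so set C10 and C11 (2R,3R, syn) together.

**Step 2**
Reactants: 4
Product: 5 (2R,3R)-3-hydroxy-N-methoxy-N,2-dimethyl-3-(4-methylfuran-2-yl)propanamide
Conditions: MeONHMe·HCl, AlMe3, THF, −20 → 0 °C
Reagents that add atoms: N,O-dimethylhydroxylamine hydrochloride, CNOC.Cl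
Why: Transamidation of the imide by the aluminium amide (Weinreb amide formation), helped by the free β-hydroxyl, should release the auxiliary without touching C10 or C11.

**Step 3**
Reactants: 5
Product: 7 (2R)-2-[(2R)-6-hydroxy-5-methyl-3-oxo-3,6-dihydro-2H-pyran-2-yl]-N-methoxy-N-methylpropanamide (C15 anomers), via open-chain Z-oxoenal 6 (not isolated)
Conditions: NBS, NaHCO3, NaOAc, THF/H2O (4:1), 0 °C
Reagents that add atoms: water, O
Why: Achmatowicz oxidative ring expansion: NBS attacks the furan at its free α-carbon (future C15), water adds, and the resulting 2,5-dihydrofuran hemiketal opens to the Z-4-oxo-enal 6, whose C11 hydroxyl then adds to the C15 aldehyde. The closest known reaction type is the NBS-mediated conversion of 2-furylcarbinols into 6-hydroxy-2H-pyran-3(6H)-ones. The only ring closed is the oxane (O, C11–C15), formed by 6-exo-trig hemiacetalisation, so the five-membered furan is exchanged for a six-membered ring that keeps all four furan carbons and gains the carbinol C–O unit. The one new stereocentre, hemiacetal C15, is set reversibly (anomeric control) and is re-ionised in step 12, whereas C11 is carried through untouched because none of its bonds is broken. The step needs chemoselective oxidation of the furan beside the N-methoxy-N-methylamide and site-selective attack at the unsubstituted furan α-position, which the high electron density of the 2,4-dialkylfuran secures. It also needs C11 (now α to the C12 ketone) not to epimerise, which the cold bicarbonate/acetate-buffered medium secures.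

**Step 4**
Reactants: 7
Product: 8 (2R)-N-methoxy-2-[(2R,6S)-6-methoxy-5-methyl-3-oxo-3,6-dihydro-2H-pyran-2-yl]-N-methylpropanamide
Conditions: HC(OMe)3, BF3·OEt2 (cat.), Et2O, 0 °C
Reagents that add atoms: trimethyl orthoformate, COC(OC)OC
Why: Acid-catalysed acetalisation of the hemiacetal through its oxocarbenium ion should give mainly the trans methyl acetal (axial methoxy, anomeric effect plus relief of allylic strain against the C14 methyl).

**Step 5**
Reactants: 8
Product: 9 (2R)-2-[(2R,3S,6S)-3-hydroxy-6-methoxy-5-methyl-3,6-dihydro-2H-pyran-2-yl]-N-methoxy-N-methylpropanamide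
Conditions: NaBH4, CeCl3·7H2O, MeOH, −78 °C
Reagents that add atoms: none
Why: Luche 1,2-reduction, in which hydride should add axially to the C12 carbonyl anti to the axial C15 methoxy group and so place the new hydroxyl trans to the C11 side chain (12S), as is usual for 2,6-trans pyranones.

**Step 6**
Reactants: 9
Product: 10 (2R)-2-[(2R,3S,5S,6S)-3-hydroxy-6-methoxy-5-methyloxan-2-yl]-N-methoxy-N-methylpropanamide
Conditions: H2 (1 atm), [Ir(cod)(PCy3)(py)]PF6 (5 mol %), CH2Cl2, rt
Reagents that add atoms: none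
Why: Hydroxyl-directed homogeneous hydrogenation, in which the cationic iridium binds the allylic C12 hydroxyl (and the cis C15 methoxy oxygen) and should deliver H2 to that face of C13=C14, leaving the C14 methyl trans to both oxygens (14S).

**Step 7**
Reactants: 10
Product: 11 (2R)-2-[(2R,3S,5S,6S)-3,6-dimethoxy-5-methyloxan-2-yl]-N-methoxy-N-methylpropanamide
Conditions: NaH, MeI, THF, 0 °C → rt
Reagents that add atoms: iodomethane, CI
Why: Williamson etherification of the secondary alkoxide, which at 0 °C should form without deprotonation of the amide α-position.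

**Step 8**
Reactants: 11
Product: 12 (2R)-2-[(2R,3S,5S,6S)-3,6-dimethoxy-5-methyloxan-2-yl]propanal
Conditions: i-Bu2AlH, THF, −78 °C; aqueous sodium potassium tartrate
Reagents that add atoms: none
Why: Partial reduction of the N-methoxy-N-methylamide through its stable chelated tetrahedral intermediate should stop at the aldehyde and keep the α-stereocentre C10.

**Step 9**
Reactants: 12
Product: 13 (2R,3S,5S,6S)-2-[(2S)-4,4-dibromobut-3-en-2-yl]-3,6-dimethoxy-5-methyloxane
Conditions: CBr4, PPh3, 2,6-lutidine, CH2Cl2, 0 °C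
Reagents that add atoms: tetrabromomethane, BrC(Br)(Br)Br
Why: Corey–Fuchs dibromo-olefination (Wittig-type reaction of the dibromomethylene ylide), whose buffered cold conditions should avoid epimerisation at C10.

**Step 10**
Reactants: 13
Product: 15 (2R,3S,5S,6S)-3,6-dimethoxy-5-methyl-2-[(2S)-pent-3-yn-2-yl]oxane, via lithium acetylide 14 (not isolated)
Conditions: n-BuLi (2.1 equiv), THF, −78 °C; then MeI, −78 °C → rt
Reagents that add atoms: iodomethane, CI
Why: Second stage of the Corey–Fuchs sequence (bromine–lithium exchange and Fritsch–Buttenberg–Wiechell rearrangement) gives the lithium acetylide, which is methylated in the same flask to the C8≡C9 methylalkyne.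

**Step 11**
Reactants: 16 benzene-1,2,4-triol
Product: 17 1,2,4-tris(methoxymethoxy)benzene
Conditions: NaH, MOMCl, DMF, 0 °C → rt, argon
Reagents that add atoms: chloromethyl methyl ether, COCCl
Why: Williamson-type O-alkylation of the three phenoxides gives acetal ethers that later serve as ortho-directing groups and as mildly removable protection.

**Step 12**
Reactants: 15; 17
Product: 21 (2R,3S,5S,6S)-3-methoxy-5-methyl-2-[(2S)-pent-3-yn-2-yl]-6-[2,3,6-tris(methoxymethoxy)phenyl]oxane, via anomeric chloride 18 (not isolated), via aryllithium 19 (not isolated), via arylzinc bromide 20 (not isolated)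
Conditions: 15, AcCl, ZnBr2 (5 mol %), CH2Cl2, 0 °C → rt, then evaporation; separately 17, n-BuLi, THF, 0 °C, then ZnBr2 (1 equiv); combined in toluene/THF, −40 °C → rt
Reagents that add atoms: none
Why: C-glycosylation of an α-chloro ether with an arylzinc reagent, in which directed ortho-lithiation between two OMOM groups fixes C16 as the attachment site and the C15 oxocarbenium ion pair should be attacked axially, anti to the pseudoaxial C14 methyl and trans to the C11 substituent (15S).

**Step 13**
Reactants: 21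
Product: 22 (2R,3S,5S,6S)-6-[3-bromo-2,5,6-tris(methoxymethoxy)phenyl]-3-methoxy-5-methyl-2-[(2S)-pent-3-yn-2-yl]oxane
Conditions: NBS (1.0 equiv), MeCN, −20 → 0 °C
Reagents that add atoms: N-bromosuccinimide, O=C1CCC(=O)N1Br
Why: Electrophilic aromatic bromination, in which C20 (para to the C17 oxygen and ortho to the C21 oxygen) should react in preference to C19 while the alkyne stays inert.

**Step 14**
Reactants: 23 (5S)-5-(hydroxymethyl)oxolan-2-one
Product: 24 (5S)-5-{[(tert-butyldiphenylsilyl)oxy]methyl}oxolan-2-one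
Conditions: TBDPSCl, imidazole, DMF, rt
Reagents that add atoms: tert-butyl(chloro)diphenylsilane, CC(C)(C)[Si](Cl)(c1ccccc1)c1ccccc1
Why: Silylation of the primary alcohol protects the future C7 oxygen, the future C6 stereocentre being taken from the chiral pool.

**Step 15**
Reactants: 24
Product: 25 (5S)-5-{[(tert-butyldiphenylsilyl)oxy]methyl}oxolan-2-ol
Conditions: i-Bu2AlH, CH2Cl2, −78 °C; aqueous sodium potassium tartrate
Reagents that add atoms: none
Why: Partial reduction of the γ-lactone at low temperature should stop at the lactol.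

**Step 16**
Reactants: 25
Product: 26 ethyl (2E,6S)-7-[(tert-butyldiphenylsilyl)oxy]-6-hydroxy-2-methylhept-2-enoate
Conditions: Ph3P=C(Me)CO2Et, toluene, 80 °C
Reagents that add atoms: ethyl 2-(triphenyl-λ5-phosphanylidene)propanoate, CCOC(=O)C(C)=P(c1ccccc1)(c1ccccc1)c1ccccc1
Why: Wittig olefination of the open hydroxy-aldehyde form of the lactol by a stabilised ylide should give the (E)-trisubstituted enoate (C2=C3).

**Step 17**
Reactants: 26
Product: 27 ethyl (2E,6S)-7-[(tert-butyldiphenylsilyl)oxy]-6-methoxy-2-methylhept-2-enoate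
Conditions: Me3OBF4, 1,8-bis(dimethylamino)naphthalene, CH2Cl2, rt
Reagents that add atoms: trimethyloxonium tetrafluoroborate, C[O+](C)C.F[B-](F)(F)F
Why: O-Methylation under non-basic conditions should avoid both intramolecular oxa-Michael addition to the enoate and silyl migration.

**Step 18**
Reactants: 27
Product: 28 ethyl (2E,6S)-7-hydroxy-6-methoxy-2-methylhept-2-enoate
Conditions: Bu4NF, AcOH, THF, 0 °C → rt
Reagents that add atoms: none
Why: Fluoride-mediated desilylation, buffered with acetic acid so that the liberated alkoxide cannot add to the enoate.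

**Step 19**
Reactants: 28
Product: 29 ethyl (2E,6S)-6-methoxy-2-methyl-7-oxohept-2-enoate
Conditions: Dess–Martin periodinane, NaHCO3, CH2Cl2, 0 °C → rt; used at once
Reagents that add atoms: none
Why: Buffered hypervalent-iodine oxidation should give the configurationally labile α-methoxy aldehyde without epimerisation at C6.

**Step 20**
Reactants: 22; 29
Product: 32 ethyl (2E,6S,7S,8E,10S)-10-{(2R,3S,5S,6S)-6-[3-bromo-2,5,6-tris(methoxymethoxy)phenyl]-3-methoxy-5-methyloxan-2-yl}-7-hydroxy-6-methoxy-2,8-dimethylundeca-2,8-dienoate, via alkenylzirconocene chloride 30 (not isolated), via alkenyl(methyl)zinc 31 (not isolated)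
Conditions: 22, Cp2ZrHCl (1.5 equiv), THF, 50 °C; solvent change to CH2Cl2; Me2Zn, −78 °C; then 29, −78 → 0 °C; aqueous NH4Cl
Reagents that add atoms: none
Why: Hydrozirconation–zinc transmetalation–aldehyde addition, in which syn-addition of Zr–H places the metal on the less hindered C8 to give the E-alkenyl metal, and zinc chelation between the aldehyde and the α-methoxy oxygen should give the 6,7-syn (7S) allylic alcohol.

**Step 21**
Reactants: 32
Product: 33 (2E,6S,7S,8E,10S)-10-{(2R,3S,5S,6S)-6-[3-bromo-2,5,6-tris(methoxymethoxy)phenyl]-3-methoxy-5-methyloxan-2-yl}-7-hydroxy-6-methoxy-2,8-dimethylundeca-2,8-dienoic acid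
Conditions: LiOH, THF/MeOH/H2O, rt → 40 °C; dilute HCl to pH 4 at 0 °C
Reagents that add atoms: lithium hydroxide, [Li+].[OH-]
Why: Saponification of the ethyl enoate, which the aryl bromide, MOM ethers and alkenes should survive.

**Step 22**
Reactants: 33
Product: 35 (2E,6S,7S,8E,10S)-10-{(2R,3S,5S,6S)-6-[3-bromo-2,5,6-tris(methoxymethoxy)phenyl]-3-methoxy-5-methyloxan-2-yl}-7-hydroxy-6-methoxy-2,8-dimethylundeca-2,8-dienamide, via mixed carbonic anhydride 34 (not isolated)
Conditions: i-BuOCOCl, N-methylmorpholine, THF, −20 °C; then NH3 (0.5 M in dioxane), −20 °C → rt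
Reagents that add atoms: ammonia, N
Why: Mixed-anhydride amidation, in which the carboxylate should be activated much faster than the hindered C7 hydroxyl and ammonia should attack the less hindered acyl carbonyl.

**Step 23**
Reactants: 35
Product: 36 tris-MOM-protected 19-membered macrolactam (C1 amide nitrogen on C20; 17,18,21-tris(methoxymethoxy)arene; 6S,7S,10S,11R,12S,14S,15S; 2E,8E)
Conditions: CuI (50 mol %), N,N′-dimethylethylenediamine, K2CO3, toluene (1 mM), 100 °C
Reagents that add atoms: none
Why: Intramolecular Goldberg-type amidation of the aryl bromide (monovalent copper with a diamine ligand), a ring closure established for 19-membered benzenoid ansa-lactams, should arylate the amide N–H in preference to the C7 hydroxyl.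

**Step 24**
Reactants: 36
Product: 38 target hydroxyquinone macrolactam CNP0204467.1, via hydroquinone triol 37 (not isolated)
Conditions: HCl (1 M) in MeOH/THF, 0 °C → rt, argon; then pH 7 phosphate buffer, air
Reagents that add atoms: none
Why: Acid-catalysed acetal cleavage of the three aryl MOM ethers should give the 1,2,4-trihydroxyarene, which autoxidises to the 2-hydroxy-1,4-benzoquinone; because hydroxy-para-quinone and hydroxy-ortho-quinone are tautomers, no regiochemical question arises.

**Compound list**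

1 | 4-methylfuran-2-carbaldehyde | Cc1coc(C=O)c1 | starting material
2 | (4R)-4-benzyl-3-propanoyl-1,3-oxazolidin-2-one | CCC(=O)N1C(=O)OC[C@H]1Cc1ccccc1 | starting material
3 | Z-dibutylboron enolate of 2 | C/C=C(\OB(CCCC)CCCC)N1C(=O)OC[C@H]1Cc1ccccc1 | intermediate
4 | (4R)-4-benzyl-3-[(2R,3R)-3-hydroxy-2-methyl-3-(4-methylfuran-2-yl)propanoyl]-1,3-oxazolidin-2-one | Cc1coc(c1)[C@H](O)[C@@H](C)C(=O)N1C(=O)OC[C@H]1Cc1ccccc1 | intermediate
5 | (2R,3R)-3-hydroxy-N-methoxy-N,2-dimethyl-3-(4-methylfuran-2-yl)propanamide | Cc1coc(c1)[C@H](O)[C@@H](C)C(=O)N(C)OC | intermediate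
6 | (2R,3R,5Z)-3-hydroxy-N-methoxy-N,2,6-trimethyl-4,7-dioxohept-5-enamide | CON(C)C(=O)[C@H](C)[C@@H](O)C(=O)/C=C(/C)C=O | intermediate
7 | (2R)-2-[(2R)-6-hydroxy-5-methyl-3-oxo-3,6-dihydro-2H-pyran-2-yl]-N-methoxy-N-methylpropanamide (C15 anomers) | O=C1C=C(C)C(O)O[C@@H]1[C@@H](C)C(=O)N(C)OC | intermediate
8 | (2R)-N-methoxy-2-[(2R,6S)-6-methoxy-5-methyl-3-oxo-3,6-dihydro-2H-pyran-2-yl]-N-methylpropanamide | O=C1C=C(C)[C@@H](OC)O[C@@H]1[C@@H](C)C(=O)N(C)OC | intermediate
9 | (2R)-2-[(2R,3S,6S)-3-hydroxy-6-methoxy-5-methyl-3,6-dihydro-2H-pyran-2-yl]-N-methoxy-N-methylpropanamide | O[C@H]1C=C(C)[C@@H](OC)O[C@@H]1[C@@H](C)C(=O)N(C)OC | intermediate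
10 | (2R)-2-[(2R,3S,5S,6S)-3-hydroxy-6-methoxy-5-methyloxan-2-yl]-N-methoxy-N-methylpropanamide | O[C@H]1C[C@H](C)[C@@H](OC)O[C@@H]1[C@@H](C)C(=O)N(C)OC | intermediate
11 | (2R)-2-[(2R,3S,5S,6S)-3,6-dimethoxy-5-methyloxan-2-yl]-N-methoxy-N-methylpropanamide | CO[C@H]1C[C@H](C)[C@@H](OC)O[C@@H]1[C@@H](C)C(=O)N(C)OC | intermediate
12 | (2R)-2-[(2R,3S,5S,6S)-3,6-dimethoxy-5-methyloxan-2-yl]propanal | CO[C@H]1C[C@H](C)[C@@H](OC)O[C@@H]1[C@@H](C)C=O | intermediate
13 | (2R,3S,5S,6S)-2-[(2S)-4,4-dibromobut-3-en-2-yl]-3,6-dimethoxy-5-methyloxane | CO[C@H]1C[C@H](C)[C@@H](OC)O[C@@H]1[C@@H](C)C=C(Br)Br | intermediate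
14 | lithium acetylide of the C8≡C9 alkyne | CO[C@H]1C[C@H](C)[C@@H](OC)O[C@@H]1[C@@H](C)C#C[Li] | intermediate
15 | (2R,3S,5S,6S)-3,6-dimethoxy-5-methyl-2-[(2S)-pent-3-yn-2-yl]oxane | CO[C@H]1C[C@H](C)[C@@H](OC)O[C@@H]1[C@@H](C)C#CC | intermediate
16 | benzene-1,2,4-triol | Oc1ccc(O)c(O)c1 | starting material
17 | 1,2,4-tris(methoxymethoxy)benzene | COCOc1ccc(OCOC)c(OCOC)c1 | intermediate
18 | (2R,3S,5S)-6-chloro-3-methoxy-5-methyl-2-[(2S)-pent-3-yn-2-yl]oxane | CO[C@H]1C[C@H](C)C(Cl)O[C@@H]1[C@@H](C)C#CC | intermediate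
19 | [2,3,6-tris(methoxymethoxy)phenyl]lithium | COCOc1ccc(OCOC)c(OCOC)c1[Li] | intermediate
20 | bromo[2,3,6-tris(methoxymethoxy)phenyl]zinc | COCOc1ccc(OCOC)c(OCOC)c1[Zn]Br | intermediate
21 | (2R,3S,5S,6S)-3-methoxy-5-methyl-2-[(2S)-pent-3-yn-2-yl]-6-[2,3,6-tris(methoxymethoxy)phenyl]oxane | CO[C@H]1C[C@H](C)[C@@H](c2c(OCOC)ccc(OCOC)c2OCOC)O[C@@H]1[C@@H](C)C#CC | intermediate
22 | (2R,3S,5S,6S)-6-[3-bromo-2,5,6-tris(methoxymethoxy)phenyl]-3-methoxy-5-methyl-2-[(2S)-pent-3-yn-2-yl]oxane | CO[C@H]1C[C@H](C)[C@@H](c2c(OCOC)c(Br)cc(OCOC)c2OCOC)O[C@@H]1[C@@H](C)C#CC | intermediate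
23 | (5S)-5-(hydroxymethyl)oxolan-2-one | O=C1CC[C@@H](CO)O1 | starting material
24 | (5S)-5-{[(tert-butyldiphenylsilyl)oxy]methyl}oxolan-2-one | O=C1CC[C@@H](CO[Si](c2ccccc2)(c2ccccc2)C(C)(C)C)O1 | intermediate
25 | (5S)-5-{[(tert-butyldiphenylsilyl)oxy]methyl}oxolan-2-ol | OC1CC[C@@H](CO[Si](c2ccccc2)(c2ccccc2)C(C)(C)C)O1 | intermediate
26 | ethyl (2E,6S)-7-[(tert-butyldiphenylsilyl)oxy]-6-hydroxy-2-methylhept-2-enoate | CC(C)(C)[Si](c1ccccc1)(c1ccccc1)OC[C@@H](O)CC/C=C(\C)C(=O)OCC | intermediate
27 | ethyl (2E,6S)-7-[(tert-butyldiphenylsilyl)oxy]-6-methoxy-2-methylhept-2-enoate | CC(C)(C)[Si](c1ccccc1)(c1ccccc1)OC[C@@H](OC)CC/C=C(\C)C(=O)OCC | intermediate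
28 | ethyl (2E,6S)-7-hydroxy-6-methoxy-2-methylhept-2-enoate | OC[C@@H](OC)CC/C=C(\C)C(=O)OCC | intermediate
29 | ethyl (2E,6S)-6-methoxy-2-methyl-7-oxohept-2-enoate | O=C[C@@H](OC)CC/C=C(\C)C(=O)OCC | intermediate
30 | (E)-alkenylzirconocene chloride from 22 (Zr on C8) | CO[C@H]1C[C@H](C)[C@@H](c2c(OCOC)c(Br)cc(OCOC)c2OCOC)O[C@@H]1[C@@H](C)/C=C(\C)[Zr](Cl)(C3C=CC=C3)C3C=CC=C3 | intermediate
31 | (E)-alkenyl(methyl)zinc from 30 (Zn on C8) | CO[C@H]1C[C@H](C)[C@@H](c2c(OCOC)c(Br)cc(OCOC)c2OCOC)O[C@@H]1[C@@H](C)/C=C(\C)[Zn]C | intermediate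
32 | ethyl (2E,6S,7S,8E,10S)-10-{(2R,3S,5S,6S)-6-[3-bromo-2,5,6-tris(methoxymethoxy)phenyl]-3-methoxy-5-methyloxan-2-yl}-7-hydroxy-6-methoxy-2,8-dimethylundeca-2,8-dienoate | CO[C@H]1C[C@H](C)[C@@H](c2c(OCOC)c(Br)cc(OCOC)c2OCOC)O[C@@H]1[C@@H](C)/C=C(\C)[C@H](O)[C@@H](OC)CC/C=C(\C)C(=O)OCC | intermediate
33 | corresponding undeca-2,8-dienoic acid | CO[C@H]1C[C@H](C)[C@@H](c2c(OCOC)c(Br)cc(OCOC)c2OCOC)O[C@@H]1[C@@H](C)/C=C(\C)[C@H](O)[C@@H](OC)CC/C=C(\C)C(=O)O | intermediate
34 | isobutyl carbonic mixed anhydride of 33 | CO[C@H]1C[C@H](C)[C@@H](c2c(OCOC)c(Br)cc(OCOC)c2OCOC)O[C@@H]1[C@@H](C)/C=C(\C)[C@H](O)[C@@H](OC)CC/C=C(\C)C(=O)OC(=O)OCC(C)C | intermediate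
35 | corresponding undeca-2,8-dienamide (primary amide) | CO[C@H]1C[C@H](C)[C@@H](c2c(OCOC)c(Br)cc(OCOC)c2OCOC)O[C@@H]1[C@@H](C)/C=C(\C)[C@H](O)[C@@H](OC)CC/C=C(\C)C(N)=O | intermediate
36 | tris-MOM-protected 19-membered macrolactam | CO[C@H]1C[C@H](C)[C@@H]2O[C@@H]1[C@@H](C)/C=C(\C)[C@H](O)[C@@H](OC)CC/C=C(\C)C(=O)Nc1cc(OCOC)c(OCOC)c2c1OCOC | intermediate
37 | 17,18,21-trihydroxyarene (hydroquinone) macrolactam | CO[C@H]1C[C@H](C)[C@@H]2O[C@@H]1[C@@H](C)/C=C(\C)[C@H](O)[C@@H](OC)CC/C=C(\C)C(=O)Nc1cc(O)c(O)c2c1O | intermediate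
38 | CNP0204467.1, (2E,8E)-(6S,7S,10S,11R,12S,14S,15S)-11,15-epoxy-7,17-dihydroxy-6,12-dimethoxy-2,8,10,14-tetramethyl ansa-lactam 18,21-quinone | CO[C@H]1C[C@H](C)[C@@H]2O[C@@H]1[C@@H](C)/C=C(\C)[C@H](O)[C@@H](OC)CC/C=C(\C)C(=O)NC1=CC(=O)C(O)=C2C1=O | target

**Step count**

Total: 24 steps. Longest linear sequence: 17 steps (steps 1–10, 12, 13, 20–24).

**Steps most likely to fail**

Step 12 (C15 arylation). What may go wrong: base-induced loss of HCl from the anomeric chloride to the enol ether, sluggish transfer of the doubly ortho-substituted aryl group, or erosion of facial selectivity at the oxocarbenium ion. The fallback sets out from 17 and 15 and returns at 21. Compound 17 is lithiated as before and quenched with B(OMe)3 and then aqueous KHF2 to give potassium trifluoro[2,3,6-tris(methoxymethoxy)phenyl]borate F1. F1 is coupled directly with the methyl acetal 15 under BF3·OEt2 in MeCN at −40 °C (Lewis acid-promoted substitution of an O,O-acetal by an organotrifluoroborate). This is a non-basic ipso-substitution that needs no anomeric halide and should show the same axial preference, giving 21.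

Step 13 (bromination at C20). What may go wrong: competing substitution at C19 or double bromination of the very electron-rich ring. The fallback sets out from 17 (with 15) and returns at 22. NBS bromination of 17 itself, where only the unhindered position para to one oxygen and ortho to another is activated, gives 1-bromo-2,4,5-tris(methoxymethoxy)benzene F2. Bromine–lithium exchange (n-BuLi, −78 °C) and quenching with Me3SiCl give trimethyl[2,4,5-tris(methoxymethoxy)phenyl]silane F3. F3 is lithiated between its two flanking OMOM groups, transmetalated with ZnBr2 and coupled with chloride 18 (made from 15 as in step 12) to the silylated aryl oxane F4. Ipso-bromodesilylation of F4 with NBS then places bromine on C20 without ambiguity and gives 22.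

Step 23 (macrolactam closure by N-arylation). What may go wrong: slow oxidative addition at the hindered, electron-rich bromide, intermolecular oligomerisation, or competing O-arylation of the C7 hydroxyl. The fallback sets out from 32 and returns at 36. Amination of 32 with benzophenone imine (Pd2(dba)3, BINAP, Cs2CO3, toluene, 100 °C) gives the N-(diphenylmethylidene)aniline F5. Transimination with NH2OH·HCl/NaOAc in MeOH gives the C20 aniline ester F6, and saponification with LiOH gives the amino acid F7. Classical macrolactamisation of F7 (BOP-Cl, i-Pr2NEt, toluene, 85 °C, high dilution), in which the amide bond is made by acylation of the aniline, gives 36.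

**Further compounds**

F1 | step 12 | potassium trifluoro[2,3,6-tris(methoxymethoxy)phenyl]borate | [K+].COCOc1ccc(OCOC)c(OCOC)c1[B-](F)(F)F
F2 | step 13 | 1-bromo-2,4,5-tris(methoxymethoxy)benzene | COCOc1c(Br)cc(OCOC)c(OCOC)c1
F3 | step 13 | trimethyl[2,4,5-tris(methoxymethoxy)phenyl]silane | COCOc1c([Si](C)(C)C)cc(OCOC)c(OCOC)c1
F4 | step 13 | (2R,3S,5S,6S)-3-methoxy-5-methyl-2-[(2S)-pent-3-yn-2-yl]-6-[2,5,6-tris(methoxymethoxy)-3-(trimethylsilyl)phenyl]oxane | CO[C@H]1C[C@H](C)[C@@H](c2c(OCOC)c([Si](C)(C)C)cc(OCOC)c2OCOC)O[C@@H]1[C@@H](C)C#CC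
F5 | step 23 | N-(diphenylmethylidene)aniline analogue of 32 (N=CPh2 on C20 in place of Br) | CO[C@H]1C[C@H](C)[C@@H](c2c(OCOC)c(N=C(c3ccccc3)c3ccccc3)cc(OCOC)c2OCOC)O[C@@H]1[C@@H](C)/C=C(\C)[C@H](O)[C@@H](OC)CC/C=C(\C)C(=O)OCC
F6 | step 23 | C20 aniline ethyl ester (NH2 in place of Br in 32) | CO[C@H]1C[C@H](C)[C@@H](c2c(OCOC)c(N)cc(OCOC)c2OCOC)O[C@@H]1[C@@H](C)/C=C(\C)[C@H](O)[C@@H](OC)CC/C=C(\C)C(=O)OCC
F7 | step 23 | C20 aniline carboxylic acid (seco amino acid) | CO[C@H]1C[C@H](C)[C@@H](c2c(OCOC)c(N)cc(OCOC)c2OCOC)O[C@@H]1[C@@H](C)/C=C(\C)[C@H](O)[C@@H](OC)CC/C=C(\C)C(=O)O
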